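## Retrosynthetic overview

1. The last bond made is the side-chain CH2–CH(CH3) bond (C2'–C3'). It is formed by a phosphane-directed, copper-mediated syn-SN2' reaction of primary Grignard reagent 21 (C12 ring fragment) with allylic o-diphenylphosphanylbenzoate 19 (C19 chain fragment). The same step sets C3', creates the 4'E-olefin and ends the synthesis.
2. The enabling feature is the acyclic unit C6'(CH3)(CH=CH2)–C5'H=C4'H–C3'H(CH3): an (E)-alkene flanked by the quaternary carbon and the methyl-bearing methine. Shifting this C=C by one bond gives an (E)-propenyl carbinol on the carbon next to the quaternary vinyl carbon, which is the product of a farnesyl addition to crotonaldehyde.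
3. Chain fragment: (2E,6E)-farnesyl chloride → allyltrichlorosilane 15 → catalytic asymmetric allylation of (E)-but-2-enal, which sets the quaternary carbon and the carbinol together (18) → ester 19.
4. Ring fragment: the cyclohexane ring is bought as 4,4-dimethylcyclohexenone; no ring is formed in the route. Methyl (asymmetric) and vinyl (trans) are added to the two β-carbons of dienone 2, the carbonyl is exchanged for the exocyclic methylene, and the vinyl group becomes CH2CH2I (13).

Key step: step 12

Assumption: the sense of induction of the two chiral catalysts is taken by analogy with simple substrates ((R,S,S)-phosphoramidite gives (5S)-4; (R,R)-bisphosphoramide gives Si-face attack on 16); should either prove opposite, the antipodal catalyst is used and nothing else changes.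

## Route

Step 1
Reactants: 1 4,4-dimethylcyclohex-2-en-1-one
Product: 2 4,4-dimethylcyclohexa-2,5-dien-1-one
Conditions: DDQ (1.5 equiv), 1,4-dioxane, reflux
Reagents that add atoms: none
Why: Quinone dehydrogenation of an enone at its only CH2–CH2 pair should give the cross-conjugated dienone; no stereocentre is involved.

Step 2
Reactants: 2 4,4-dimethylcyclohexa-2,5-dien-1-one
Product: 4 (5S)-4,4,5-trimethylcyclohex-2-en-1-one, via methylzinc dienolate 3 (not isolated)
Conditions: Me2Zn (1.5 equiv), Cu(OTf)2 (2 mol %), (R,S,S)-phosphoramidite [(R)-1,1'-binaphthalene-2,2'-diyl N,N-bis((S)-1-phenylethyl)phosphoramidite, 4 mol %], toluene, −25 °C; aq. NH4Cl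
Reagents that add atoms: dimethylzinc C[Zn]C
Why: Copper-catalysed asymmetric conjugate addition of a dialkylzinc: the two enone arms of 2 are equivalent, the ligand selects one enantiotopic face of the β-carbon and so sets the ring methyl stereocentre (5S), and the zinc dienolate formed is no longer an acceptor, so only one methyl should add.

Step 3
Reactants: 4 (5S)-4,4,5-trimethylcyclohex-2-en-1-one
Product: 5 {[(3S,5S)-3-ethenyl-4,4,5-trimethylcyclohex-1-en-1-yl]oxy}trimethylsilane
Conditions: CH2=CHMgBr (1.5 equiv), CuBr·SMe2 (10 mol %), TMSCl (2 equiv), DMPU (2 equiv), THF, −78 °C; Et3N, cold aq. NaHCO3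
Reagents that add atoms: vinylmagnesium bromide C=C[Mg]Br; chlorotrimethylsilane C[Si](C)(C)Cl
Why: Copper-catalysed, TMSCl-accelerated conjugate addition of a vinyl Grignard reagent; axial attack on the half-chair with the C5 methyl pseudo-equatorial should place the vinyl group trans to that methyl (the known trans-3,5 preference of 5-substituted cyclohexenones), and silylation fixes the enolate toward C2.

Step 4
Reactants: 5 {[(3S,5S)-3-ethenyl-4,4,5-trimethylcyclohex-1-en-1-yl]oxy}trimethylsilane
Product: 8 (3R,5S)-3-ethenyl-4,4,5-trimethyl-2-methylidenecyclohexan-1-one, via Mannich base 6 (not isolated), via ammonium iodide 7 (not isolated)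
Conditions: CH2=NMe2+ I− (1.5 equiv), CH2Cl2, 0 °C to rt; aq. NaHCO3; MeI (5 equiv), Et2O, rt; aq. NaHCO3/CH2Cl2, rt
Reagents that add atoms: N,N-dimethylmethyleneiminium iodide C=[N+](C)C.[I-]
Why: Mannich reaction of the regiodefined silyl enol ether with the preformed iminium salt, then quaternisation and E1cB loss of trimethylamine, should give the α-methylene ketone; only hydrogencarbonate is used as base and 8 is reduced at once, because the doubly allylic C3–H makes isomerisation into conjugation the main hazard.

Step 5
Reactants: 8 (3R,5S)-3-ethenyl-4,4,5-trimethyl-2-methylidenecyclohexan-1-one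
Product: 9 (3R,5S)-3-ethenyl-4,4,5-trimethyl-2-methylidenecyclohexan-1-ol (both C1 epimers)
Conditions: NaBH4 (1.1 equiv), CeCl3·7H2O (1.1 equiv), MeOH, −78 to 0 °C
Reagents that add atoms: none
Why: Luche reduction should give clean 1,2-reduction of the enone; the configuration of the new carbinol carbon is irrelevant because it becomes CH2 in step 7.

Step 6
Reactants: 9 (3R,5S)-3-ethenyl-4,4,5-trimethyl-2-methylidenecyclohexan-1-ol
Product: 10 methyl (3R,5S)-3-ethenyl-4,4,5-trimethyl-2-methylidenecyclohexyl carbonate (both C1 epimers)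
Conditions: ClCO2Me (1.5 equiv), pyridine, DMAP (cat.), CH2Cl2, 0 °C to rt
Reagents that add atoms: methyl chloroformate COC(=O)Cl
Why: Standard acylation of a secondary allylic alcohol gives the allylic carbonate needed for ionisation by zerovalent palladium.

Step 7
Reactants: 10 methyl (3R,5S)-3-ethenyl-4,4,5-trimethyl-2-methylidenecyclohexyl carbonate
Product: 11 (2S,6S)-2-ethenyl-1,1,6-trimethyl-3-methylidenecyclohexane
Conditions: Pd(OAc)2 (5 mol %), n-Bu3P (20 mol %), HCO2H (2 equiv), Et3N (3 equiv), THF, rt to 40 °C
Reagents that add atoms: none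
Why: Palladium-catalysed hydrogenolysis of an allylic carbonate with formate: the π-allylpalladium formate loses CO2 and delivers hydride to the more substituted (ring) terminus, the known route to exocyclic 1,1-disubstituted alkenes; the two ring stereocentres are not part of the allyl system.

Step 8
Reactants: 11 (2S,6S)-2-ethenyl-1,1,6-trimethyl-3-methylidenecyclohexane
Product: 13 (2S,6S)-2-(2-iodoethyl)-1,1,6-trimethyl-3-methylidenecyclohexane, via alkylzirconocene chloride 12 (not isolated)
Conditions: Cp2Zr(H)Cl (1.3 equiv), THF, rt; then I2 (1.3 equiv), 0 °C; aq. Na2S2O3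
Reagents that add atoms: iodine II
Why: Hydrozirconation is much faster for a monosubstituted vinyl group than for a 1,1-disubstituted alkene and places zirconium on the terminal carbon; iodinolysis of the C–Zr bond then gives the primary iodide.

Step 9
Reactants: 14 (2E,6E)-1-chloro-3,7,11-trimethyldodeca-2,6,10-triene (farnesyl chloride)
Product: 15 trichloro[(2E,6E)-3,7,11-trimethyldodeca-2,6,10-trien-1-yl]silane
Conditions: HSiCl3 (1.5 equiv), CuCl (5 mol %), i-Pr2NEt (1.5 equiv), Et2O, 0 °C to rt; filtration, short-path distillation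
Reagents that add atoms: trichlorosilane Cl[SiH](Cl)Cl
Why: Copper-catalysed silylation of an allylic chloride with trichlorosilane and an amine base should give the linear allyltrichlorosilane with retention of the 2E geometry.

Step 10
Reactants: 15 trichloro[(2E,6E)-3,7,11-trimethyldodeca-2,6,10-trien-1-yl]silane; 16 (E)-but-2-enal
Product: 18 (2E,4R,5S,8E)-5-ethenyl-5,9,13-trimethyltetradeca-2,8,12-trien-4-ol, via trichlorosilyl ether 17 (not isolated)
Conditions: 15 (1.5 equiv), (R,R)-bisphosphoramide [N,N'-dimethylpentane-1,5-diamine bridging two P(=O) units, each chelated by (2R,2'R)-2,2'-bipyrrolidine; 10 mol %], i-Pr2NEt (2 equiv), CH2Cl2, −78 °C; sat. aq. NaHCO3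
Reagents that add atoms: none
Why: Chiral Lewis-base-catalysed allylation of a conjugated aldehyde with a γ,γ-disubstituted allyltrichlorosilane through a closed chair transition state at hexacoordinate silicon: the 2E geometry of 15 fixes the relative configuration (chain anti and methyl syn to oxygen) and the catalyst selects the Si face of the enal, so the quaternary carbon (5S) and the carbinol carbon (4R) are set together.

Step 11
Reactants: 18 (2E,4R,5S,8E)-5-ethenyl-5,9,13-trimethyltetradeca-2,8,12-trien-4-ol
Product: 19 (2E,4R,5S,8E)-5-ethenyl-5,9,13-trimethyltetradeca-2,8,12-trien-4-yl 2-(diphenylphosphanyl)benzoate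
Conditions: 2-Ph2P-C6H4CO2H (1.1 equiv), DCC (1.2 equiv), DMAP (0.2 equiv), CH2Cl2, rt, argon
Reagents that add atoms: 2-(diphenylphosphanyl)benzoic acid OC(=O)c1ccccc1P(c1ccccc1)c1ccccc1
Why: Steglich esterification installs the o-diphenylphosphanylbenzoate, which serves as both leaving group and directing group in the key step.

Step 12
Reactants: 13 (2S,6S)-2-(2-iodoethyl)-1,1,6-trimethyl-3-methylidenecyclohexane; 19 (2E,4R,5S,8E)-5-ethenyl-5,9,13-trimethyltetradeca-2,8,12-trien-4-yl 2-(diphenylphosphanyl)benzoate
Product: 22 (2S,6S)-2-[(3S,4E,6S,9E)-6-ethenyl-3,6,10,14-tetramethylpentadeca-4,9,13-trien-1-yl]-1,1,6-trimethyl-3-methylidenecyclohexane, via alkyllithium 20 (not isolated), via alkylmagnesium bromide 21 (not isolated)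
Conditions: 13 (1.3 equiv), t-BuLi (2.0 equiv per 13), Et2O/pentane, −78 °C; MgBr2·OEt2 (1.1 equiv per 13), −78 to 0 °C; this solution added over 1 h to 19 (1.0 equiv) and CuBr·SMe2 (0.5 equiv), Et2O, rt; aq. NH4Cl
Reagents that add atoms: none
Why: The Grignard reagent transmetalates to monovalent copper held by the phosphane of the o-diphenylphosphanylbenzoate, so the alkyl group is delivered intramolecularly to the γ-carbon (the CH3-bearing alkene carbon) on the face that carries the ester oxygen, through syn oxidative addition to a σ-allyl trivalent copper species and reductive elimination with loss of the carboxylate (syn-SN2'). The closest known reaction type is the o-diphenylphosphanylbenzoate-directed copper-mediated allylic substitution of acyclic secondary (E)-allylic esters with primary alkyl Grignard reagents, which is used to build methyl-branched stereocentres with complete allylic transposition. No ring is closed. The new stereocentre C3' (S) is controlled by the carbinol centre C4 (R) of 19 through syn 1,3-chirality transfer in the conformer that keeps the carbinol hydrogen eclipsed with the alkene and the quaternary substituent outside (A1,3 strain), and the same conformer makes the new C4'=C5' double bond E. The step needs γ- over α-attack, syn over anti delivery and inertness of the four other alkenes: the neopentyl α-carbon and the tether disfavour α-attack, slow addition of 21 keeps the amount of untethered cuprate (the source of anti attack) low, and unactivated alkenes do not react with alkylcopper species. The hindered ester carbonyl should not be attacked at room temperature under these conditions.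

## Compound list

1 | 4,4-dimethylcyclohex-2-en-1-one | CC1(C)CCC(=O)C=C1 | starting material
2 | 4,4-dimethylcyclohexa-2,5-dien-1-one | CC1(C)C=CC(=O)C=C1 | intermediate
3 | methyl[(3S)-3,4,4-trimethylcyclohexa-1,5-dien-1-olato]zinc | C1=CC(O[Zn]C)=C[C@H](C)C1(C)C | intermediate (not isolated)
4 | (5S)-4,4,5-trimethylcyclohex-2-en-1-one | C1=CC(=O)C[C@H](C)C1(C)C | intermediate
5 | {[(3S,5S)-3-ethenyl-4,4,5-trimethylcyclohex-1-en-1-yl]oxy}trimethylsilane | C=C[C@H]1C=C(O[Si](C)(C)C)C[C@H](C)C1(C)C | intermediate
6 | (3S,5S)-2-[(dimethylamino)methyl]-3-ethenyl-4,4,5-trimethylcyclohexan-1-one (C2 epimers) | C=C[C@H]1C(CN(C)C)C(=O)C[C@H](C)C1(C)C | intermediate (not isolated)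
7 | {[(4S,6S)-6-ethenyl-4,5,5-trimethyl-2-oxocyclohexyl]methyl}trimethylammonium iodide (C1 epimers) | C=C[C@H]1C(C[N+](C)(C)C)C(=O)C[C@H](C)C1(C)C.[I-] | intermediate (not isolated)
8 | (3R,5S)-3-ethenyl-4,4,5-trimethyl-2-methylidenecyclohexan-1-one | C=C[C@H]1C(=C)C(=O)C[C@H](C)C1(C)C | intermediate
9 | (3R,5S)-3-ethenyl-4,4,5-trimethyl-2-methylidenecyclohexan-1-ol (C1 epimers) | C=C[C@H]1C(=C)C(O)C[C@H](C)C1(C)C | intermediate
10 | methyl (3R,5S)-3-ethenyl-4,4,5-trimethyl-2-methylidenecyclohexyl carbonate (C1 epimers) | C=C[C@H]1C(=C)C(OC(=O)OC)C[C@H](C)C1(C)C | intermediate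
11 | (2S,6S)-2-ethenyl-1,1,6-trimethyl-3-methylidenecyclohexane | C=C[C@H]1C(=C)CC[C@H](C)C1(C)C | intermediate
12 | chlorobis(cyclopentadienyl){2-[(1S,3S)-2,2,3-trimethyl-6-methylidenecyclohexyl]ethyl}zirconium (cyclopentadienyl rings written as σ-bonded C5H5) | Cl[Zr](CC[C@H]1C(=C)CC[C@H](C)C1(C)C)(C1C=CC=C1)C1C=CC=C1 | intermediate (not isolated)
13 | (2S,6S)-2-(2-iodoethyl)-1,1,6-trimethyl-3-methylidenecyclohexane | ICC[C@H]1C(=C)CC[C@H](C)C1(C)C | intermediate
14 | (2E,6E)-1-chloro-3,7,11-trimethyldodeca-2,6,10-triene (farnesyl chloride) | CC(C)=CCC/C(C)=C/CC/C(C)=C/CCl | starting material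
15 | trichloro[(2E,6E)-3,7,11-trimethyldodeca-2,6,10-trien-1-yl]silane | CC(C)=CCC/C(C)=C/CC/C(C)=C/C[Si](Cl)(Cl)Cl | intermediate
16 | (E)-but-2-enal (crotonaldehyde) | C/C=C/C=O | starting material
17 | trichloro{[(2E,4R,5S,8E)-5-ethenyl-5,9,13-trimethyltetradeca-2,8,12-trien-4-yl]oxy}silane | C=C[C@@](C)([C@H](O[Si](Cl)(Cl)Cl)/C=C/C)CC/C=C(\C)CCC=C(C)C | intermediate (not isolated)
18 | (2E,4R,5S,8E)-5-ethenyl-5,9,13-trimethyltetradeca-2,8,12-trien-4-ol | C=C[C@@](C)([C@H](O)/C=C/C)CC/C=C(\C)CCC=C(C)C | intermediate
19 | (2E,4R,5S,8E)-5-ethenyl-5,9,13-trimethyltetradeca-2,8,12-trien-4-yl 2-(diphenylphosphanyl)benzoate | C=C[C@@](C)([C@H](OC(=O)c1ccccc1P(c1ccccc1)c1ccccc1)/C=C/C)CC/C=C(\C)CCC=C(C)C | intermediate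
20 | {2-[(1S,3S)-2,2,3-trimethyl-6-methylidenecyclohexyl]ethyl}lithium | [Li]CC[C@H]1C(=C)CC[C@H](C)C1(C)C | intermediate (not isolated)
21 | {2-[(1S,3S)-2,2,3-trimethyl-6-methylidenecyclohexyl]ethyl}magnesium bromide | Br[Mg]CC[C@H]1C(=C)CC[C@H](C)C1(C)C | intermediate (not isolated)
22 | (2S,6S)-2-[(3S,4E,6S,9E)-6-ethenyl-3,6,10,14-tetramethylpentadeca-4,9,13-trien-1-yl]-1,1,6-trimethyl-3-methylidenecyclohexane | C=C[C@@](C)(/C=C/[C@@H](C)CC[C@H]1C(=C)CC[C@H](C)C1(C)C)CC/C=C(\C)CCC=C(C)C | target

## Step count

Total steps: 12 (ring fragment steps 1–8, chain fragment steps 9–11, union step 12).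
Longest linear sequence: 9 steps (steps 1–8, then step 12).

## Steps most likely to fail

**Step 12.** The tether control may be lost: alkyl transfer from untethered cuprate to the face opposite the ester, or at the carbinol carbon, would erode the configuration at C3' and the regiochemistry, and copper transfer to the crowded ester may be slow. The fallback sets out from 13 and 18 and comes back at 22. It forms the same bond by an Ireland–Claisen rearrangement, which is suprafacial on the allyl unit and therefore gives the same 3'S centre and E-olefin. Iodide 13 is lithiated as in step 12 (to 20) and carboxylated with CO2 to 3-[(1S,3S)-2,2,3-trimethyl-6-methylidenecyclohexyl]propanoic acid F1. Steglich esterification of F1 with 18 gives the allylic propanoate F2. Enolisation (LDA, TMSCl, THF, −78 °C) gives the silyl ketene acetal F3, which on warming should rearrange through a chair transition state (quaternary group equatorial) to the trimethylsilyl ester F4 and, after aqueous acid, the carboxylic acid F5, which carries the extra carboxyl on the CH2 carbon of the new bond. F5 is converted with 2-mercaptopyridine N-oxide and DCC into the N-acyloxy-2-thiopyridone F6. Barton decarboxylation of F6 (t-BuSH in excess, visible light, rt) gives 22; the thiol concentration is kept high so that hydrogen transfer outruns rearrangement of the homoallylic radical.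

**Step 10.** Turnover may be low and enantiofacial discrimination weak with a small aliphatic enal, giving material of insufficient enantiomeric purity; the relative configuration is secured by the closed transition state.

**Step 8.** Discrimination between the hindered vinyl group and the exocyclic methylene in the Zr–H addition may be incomplete, or addition to the hindered vinyl group may be slow. The fallback sets out from 11 and comes back at 13. Hydrosilylation with HSi(OEt)3 and Pt2[(CH2=CHSiMe2)2O]3 (zerovalent platinum, toluene, rt), which is selective for monosubstituted alkenes, gives triethoxy{2-[(1S,3S)-2,2,3-trimethyl-6-methylidenecyclohexyl]ethyl}silane F7. Tamao–Fleming oxidation (H2O2, KF, KHCO3, THF/MeOH) gives 2-[(1S,3S)-2,2,3-trimethyl-6-methylidenecyclohexyl]ethan-1-ol F8. Iodination of F8 (I2, PPh3, imidazole, CH2Cl2) gives 13.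

## Further compounds

F1 | step 12 | 3-[(1S,3S)-2,2,3-trimethyl-6-methylidenecyclohexyl]propanoic acid | OC(=O)CC[C@H]1C(=C)CC[C@H](C)C1(C)C
F2 | step 12 | (2E,4R,5S,8E)-5-ethenyl-5,9,13-trimethyltetradeca-2,8,12-trien-4-yl 3-[(1S,3S)-2,2,3-trimethyl-6-methylidenecyclohexyl]propanoate | C=C[C@@](C)([C@H](OC(=O)CC[C@H]1C(=C)CC[C@H](C)C1(C)C)/C=C/C)CC/C=C(\C)CCC=C(C)C
F3 | step 12 | trimethylsilyl ketene acetal of F2 (enol ether geometry not defined) | C=C[C@@](C)([C@H](OC(O[Si](C)(C)C)=CC[C@H]1C(=C)CC[C@H](C)C1(C)C)/C=C/C)CC/C=C(\C)CCC=C(C)C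
F4 | step 12 | trimethylsilyl (3R,4E,6S,9E)-6-ethenyl-3,6,10,14-tetramethyl-2-{[(1S,3S)-2,2,3-trimethyl-6-methylidenecyclohexyl]methyl}pentadeca-4,9,13-trienoate (C2 epimers) | C=C[C@@](C)(/C=C/[C@@H](C)C(C(=O)O[Si](C)(C)C)C[C@H]1C(=C)CC[C@H](C)C1(C)C)CC/C=C(\C)CCC=C(C)C
F5 | step 12 | (3R,4E,6S,9E)-6-ethenyl-3,6,10,14-tetramethyl-2-{[(1S,3S)-2,2,3-trimethyl-6-methylidenecyclohexyl]methyl}pentadeca-4,9,13-trienoic acid (C2 epimers) | C=C[C@@](C)(/C=C/[C@@H](C)C(C(=O)O)C[C@H]1C(=C)CC[C@H](C)C1(C)C)CC/C=C(\C)CCC=C(C)C
F6 | step 12 | 2-thioxopyridin-1(2H)-yl ester of F5 (Barton ester) | C=C[C@@](C)(/C=C/[C@@H](C)C(C(=O)ON1C=CC=CC1=S)C[C@H]1C(=C)CC[C@H](C)C1(C)C)CC/C=C(\C)CCC=C(C)C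
F7 | step 8 | triethoxy{2-[(1S,3S)-2,2,3-trimethyl-6-methylidenecyclohexyl]ethyl}silane | CCO[Si](OCC)(OCC)CC[C@H]1C(=C)CC[C@H](C)C1(C)C
F8 | step 8 | 2-[(1S,3S)-2,2,3-trimethyl-6-methylidenecyclohexyl]ethan-1-ol | OCC[C@H]1C(=C)CC[C@H](C)C1(C)C
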